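# Proposed synthesis of 6-n-heneicosyl-2,4-dimethoxyphenol (14)

## Analysis of the target

Compound 14 is one benzene ring with four substituents: a free hydroxyl at C1, methoxy groups at C2 and C4, and an unbranched saturated C21 chain at C6. C3 and C5 carry hydrogen. It has no stereocentre and no double-bond geometry, so there are no stereochemical relationships to build, and any configuration that arises on the way can be discarded. The one sensitive function is the electron-rich 4-methoxyphenol unit, which air and mild oxidants convert into a methoxy-1,4-benzoquinone. The free phenol is therefore best released last and under reducing conditions. The long chain makes every intermediate waxy and poorly soluble in cold or purely polar media, which argues against cryogenic steps on chain-bearing material. The real difficulty is regiochemical. Of three ring oxygens, exactly the one next to the chain must stay unmethylated, and the chain sits ortho to that oxygen but meta to both methoxy groups, a position that neither electrophilic substitution nor directed metalation of a simple resorcinol ether reaches directly. A practical point is that the chain is odd-numbered, whereas cheap fatty feedstocks are even-numbered. The plan rests on the ring sequence C5(H)–C6(chain)–C1(O)–C2(O)–C3(H)–C4(O). The oxygens on C2 and C4 are 1,3-related like the carbonyls of a cyclohexane-1,3-dione, C1 is the alpha carbon of one of them, and C6 is its neighbour. The arene is thus a dehydrogenated 4-alkoxy-5-alkylcyclohexane-1,3-dione whose C1 oxygen is an ether from the start and is never equivalent to the other two. Counting C6 together with the chain gives a C22 unit, so an even-numbered commodity alcohol supplies both.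

## Retrosynthetic reasoning

**14 ⇒ 13 (C1–OH masked as C1–O–CH2Ph).** The free phenol is the most fragile feature, so it is uncovered last. With benzyl ether 13 as the precursor, the final operation is a hydrogenolysis. This is neutral and reductive and cannot harm an oxidation-prone phenol, and the methyl ethers, the ring and the chain are inert to it. The forward step only has to break one benzylic C–O bond.

**13 ⇒ 11 (two O–CH3 bonds and the aromatic sextet).** Both methyl ethers are removed together with one degree of unsaturation, which leads to the alicyclic dione 11. The cut is made here because the three oxygens of 11 differ by construction. Those on the future C2 and C4 are carbonyl groups that can become enol ethers, while the one on the future C1 is already an ether. No selective methylation or demethylation of a triol is needed. The forward reaction must etherify both carbonyls and remove two hydrogens. It must do so faster than 11 expels 4, because 11 stands at the oxidation level of an arene plus 4.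

**11 ⇒ 9 (C–C bond from the future C5 to a carboxyl carbon).** An ester is put back on the ring carbon that lies between a carbonyl and the chain-bearing carbon. This costs one forward step of hydrolysis and decarboxylation. In return it reveals diester 7 as the source of two ring carbons and provides the acidity that makes the ring-forming step possible.

**9 ⇒ 6 + 7 (bonds C5–C6 and C3–C4 of 14).** These two cuts split the ring into two pieces. Enone 6 is the four-carbon piece holding C3, C2, C1 and C6 with the benzyloxy group and the chain. Diester 7 is the two-carbon piece holding C4 and C5.
- Both bonds are polarity-matched. C6 is the beta carbon of an enone whose carbonyl is C2, C3 is the methyl group of that same ketone, and C4 is an acyl carbon.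
- A cut next to C1 would require bond formation at an oxygenated carbon and offers no such match.
- One operation on achiral, acyclic partners delivers the carbocycle, all six ring carbons, and all three oxygens in the correct place and state.
- The forward reaction must achieve conjugate addition to a donor-substituted, beta-alkylated double bond and then close the ring.

**6 ⇒ 2 + 5 (the C=C bond, the future C1–C6).** Cutting the double bond makes C22 aldehyde 2 the carrier of the chain plus ring carbon C6. Phosphonate 5 then carries C1, C2 and C3, with the benzyloxy group already on the carbanion carbon. An aldol condensation of an unsymmetrical alkoxy ketone would form the same bond but would leave open on which side the ketone enolises. In 5 only one carbon is doubly activated, so the regiochemistry is fixed by connectivity and the risk of the route stays in the ring-forming step.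

**5 ⇒ 3 + 4, and 2 ⇒ 1.** The C–O bond of 5 is traced to a carbenoid O–H insertion between commercial diazo phosphonate 3 and alcohol 4. Aldehyde 2 is an oxidation-level adjustment of commodity alcohol 1. Neither step raises a selectivity question.

## Alternatives that were turned down

**Alternative 1:** The aromatic ring is bought, and two bonds are made on it: C6–C1' to the chain and C1–B as a placeholder for the C1 oxygen.
- *Key step.* Iodine–magnesium exchange on 2-iodo-3,5-dimethoxyphenyl trifluoromethanesulfonate A2, followed by warming, expels the sulfonate and releases an aryne across C1/C6. Heneicosylmagnesium bromide A3 adds at C6, the aryne carbon remote from the flanking methoxy group. The arylmagnesium left at C1 is quenched with a borate ester to give (2-heneicosyl-4,6-dimethoxyphenyl)boronic acid A1, whose C–B bond is then oxidised to give 14.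
- *For.* The route is very short. It needs no protecting group, the polarisation of the aryne by the C2 methoxy group points the addition the right way, and the C1 oxygen arrives already distinct from the other two.
- *Against.* Three organomagnesium species share one flask (the exchange reagent, A3 and the aryl product), and each can add to the aryne or consume the borate. A primary alkyl Grignard reagent with beta hydrogens can also deliver hydride to an aryne. An excess of A3 would therefore be needed, and A3 is the expensive partner, because an odd-numbered C21 halide has to be made by one-carbon degradation of a C22 feedstock. A2 also requires a regioselective iodination among three activated ring positions.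
- *Comparison.* This alternative is stronger on step count. The chosen route offers regiochemistry that follows from connectivity rather than from a selectivity ratio, a single nucleophile in the key step, and direct use of the C22 commodity because its terminal carbon becomes C6.

**Alternative 2:** Ring bond C4–C5 is cut, and the arene is traced to a four-membered ring.
- *Key step.* Heating 4-(tert-butyldimethylsilyloxy)-3-methoxy-4-(tricos-1-en-2-yl)cyclobut-2-en-1-one A5 opens it electrocyclically to a dienylketene. The ketene carbon (C4) bonds to the vinyl terminus (C5) in a six-electron closure, and enolisation gives 4-(tert-butyldimethylsilyloxy)-3-heneicosyl-5-methoxyphenol A4. Methylation of the new phenol and desilylation would complete 14.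
- *For.* The Moore-type ring expansion is a well-behaved thermal reaction. The oxygen substituent on the sp3 carbon rotates outward, so the vinyl group is placed correctly for closure. Every substituent position is programmed, and the three oxygens emerge in three different states.
- *Against.* A5 needs a squaric ester that has first been reduced at one ring carbon, and it needs a 2-metalated 1-alkene carrying the C21 chain, which again derives from odd-numbered material over several steps. It also requires cryogenic addition to a waxy partner. The count comes to roughly eight or nine steps with costly four-membered-ring starting material.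
- *Comparison.* The key step of this alternative is more predictable than that of the chosen route. The chosen route is shorter, uses commodity reagents, and avoids organolithium chemistry on chain-bearing compounds.

**Alternative 3:** Ring bond C1–C6 is cut, and the C1 oxygen is replaced retrosynthetically by a carboxyl group.
- *Key step.* Buffered base folds methyl 3,5,7-trioxooctacosanoate A7 by aldol attack of its C2 on its C7 ketone. Dehydration and enolisation then give methyl 2-heneicosyl-4,6-dihydroxybenzoate A6.
- *For.* This is the polyketide-type cyclisation that nature uses for such rings. It has a strong aromatic driving force, and the acyl end comes from an even-numbered C22 acid derivative, so the feedstock argument is as good as in the chosen route.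
- *Against.* A7 requires polyanion chemistry and can also close by Claisen or lactonisation modes. More seriously, the ring-forming step puts carbon, not oxygen, on C1. After double methylation, in which the hydrogen-bonded ortho hydroxyl is the slow one, a benzoate flanked by two ortho substituents must be taken to the aldehyde level and then through a Dakin or Baeyer–Villiger sequence and hydrolysis. This adds about four steps for one atom exchange and gives about nine steps in all.
- *Comparison.* The cyclisation of this alternative is better established. The chosen route carries the C1 oxygen from the start as a benzyl ether, so nothing has to be exchanged on the crowded arene.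

Key step: step 4

Remark on the chemistry: 5 and 8–12 are racemic and, where several stereocentres are present, are mixtures of diastereomers and keto–enol tautomers. They are drawn in the keto form without configuration, because 13 and 14 are achiral.

## Route

Step 1
Reactants: 1 docosan-1-ol
Product: 2 docosanal
Conditions: 2,2,6,6-tetramethylpiperidin-1-oxyl (TEMPO, 10 mol %), PhI(OAc)2 (1.1 equiv), CH2Cl2, 30 °C
Reagents that add atoms: none
Why: Oxoammonium-mediated oxidation of a primary alcohol stops at the aldehyde in anhydrous CH2Cl2, and it runs at or above room temperature, where the waxy alcohol stays in solution, unlike a cryogenic activated-DMSO oxidation.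

Step 2
Reactants: 3 dimethyl (1-diazo-2-oxopropyl)phosphonate; 4 benzyl alcohol
Product: 5 dimethyl [1-(benzyloxy)-2-oxopropyl]phosphonate (racemic)
Conditions: Rh2(OAc)4 (1 mol %), 4 (2 equiv), ClCH2CH2Cl, 80 °C, slow addition of neat 3
Reagents that add atoms: none
Why: Rhodium-carbenoid O–H insertion: the electrophilic carbenoid from the doubly acceptor-substituted diazo compound is captured by the alcohol oxygen, and a fast proton shift gives the alpha-alkoxy-beta-ketophosphonate. Slow addition of nitrile-free 3 into excess 4 suppresses carbene dimerisation and oxazole formation, and the racemic stereocentre disappears in step 3.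

Step 3
Reactants: 5 dimethyl [1-(benzyloxy)-2-oxopropyl]phosphonate; 2 docosanal
Product: 6 (Z)-3-(benzyloxy)pentacos-3-en-2-one
Conditions: NaH (1.05 equiv), THF, 0 °C; then 2, 0 °C to rt
Reagents that add atoms: none
Why: Horner–Wadsworth–Emmons olefination, in which the only doubly activated carbon of 5 carries the benzyloxy group, so the oxygen ends up on the alpha carbon of the enone without any regiochemical question. Reversible addition should place the chain trans to the acetyl group, which is the Z isomer, and a minor E isomer needs no removal because both converge in step 4.

Step 4
Reactants: 6 (Z)-3-(benzyloxy)pentacos-3-en-2-one; 7 dimethyl malonate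
Product: 9 methyl 5-(benzyloxy)-6-heneicosyl-2,4-dioxocyclohexane-1-carboxylate (diastereomer mixture), via Michael adduct 8 (not isolated)
Conditions: 7 (1.5 equiv), NaOMe (1.5 equiv), MeOH–THF (2:1), reflux; then 1 M HCl, 0 °C
Reagents that add atoms: none
Why: Proposed new method: the closest known reaction type is the malonate Michael–Claisen (Dieckmann-type) annulation of plain alk-3-en-2-ones to 5-alkylcyclohexane-1,3-diones, which has not been shown on an enone bearing an alpha-alkoxy donor. Sodium dimethyl malonate adds reversibly to the chain-bearing beta carbon of 6 to give 8 (bond C5–C6 of 14), and proton exchange then produces the terminal methyl ketone enolate, which attacks one malonate ester carbonyl and expels methoxide (bond C3–C4 of 14). This closure is 6-(enolendo)-exo-trig, a favoured mode, whereas the enolate on the benzyloxy side could only form a four-membered ring, so a single ring size is accessible. The benzyloxy oxygen pushes electron density onto the beta carbon and the chain hinders it, so the addition equilibrium should be less favourable than for a plain enone, but the sequence is pulled forward because 9 is deprotonated at once to a stabilised beta-tricarbonyl anion, which is why more than one equivalent of base is used. The selectivity needed is 1,4-attack over 1,2-attack and over self-condensation of 6, and a soft stabilised carbanion used in excess under equilibrating conditions secures it, since 1,2-adducts revert. Methoxide matches the methyl esters, so no ester scrambling occurs, and an alkoxide is too poor a leaving group for the benzyloxy group to be lost under base. Three stereocentres arise (C1, C5 and C6 of 9); C1 and C5 are epimerisable and should settle trans to the chain, but no control is needed because step 6 erases all three.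

Step 5
Reactants: 9 methyl 5-(benzyloxy)-6-heneicosyl-2,4-dioxocyclohexane-1-carboxylate
Product: 11 4-(benzyloxy)-5-heneicosylcyclohexane-1,3-dione, via keto acid 10 (not isolated)
Conditions: 2 M NaOH, THF–MeOH, 60 °C; then 2 M HCl to pH 3, 60 °C
Reagents that add atoms: none
Why: Ester saponification followed by decarboxylation of beta-keto acid 10 through a cyclic six-membered transition state, the classical end of the malonate annulation. In base the ring is protected as its enolate against retro-Claisen cleavage, and the acid stage is kept short and mild because 11 carries a latent leaving group.

Step 6
Reactants: 11 4-(benzyloxy)-5-heneicosylcyclohexane-1,3-dione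
Product: 13 2-(benzyloxy)-1-heneicosyl-3,5-dimethoxybenzene, via methyl enol ether 12 (not isolated)
Conditions: I2 (2 equiv), MeOH–ClCH2CH2Cl (4:1), reflux, slow addition of 11
Reagents that add atoms: methanol, CO
Why: Proposed new method: the closest known reaction type is the iodine–methanol oxidative aromatisation of 5-alkylcyclohexane-1,3-diones to resorcinol dimethyl ethers, which has not been shown on a dione carrying an alkoxy group at C4. Acid formed in situ should convert 11 via 12 into dimethoxycyclohexadienes, which iodine attacks before loss of HI gives the arene; the benzyloxy group should survive because the C4–H acidified by its oxygen is the proton most readily lost on diene formation, which places the ether on an sp2 carbon, and because ionisation at C4 would give a cation that neither methoxy group can stabilise. Adding 11 slowly to an excess of iodine should keep oxidation faster than acid-induced loss of 4.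

Step 7
Reactants: 13 2-(benzyloxy)-1-heneicosyl-3,5-dimethoxybenzene
Product: 14 6-n-heneicosyl-2,4-dimethoxyphenol
Conditions: H2 (1 atm), Pd/C (10 wt %), EtOAc–THF, rt
Reagents that add atoms: none
Why: Catalytic hydrogenolysis of a benzyl aryl ether, whose neutral reductive medium releases the oxidation-prone phenol without touching the methyl ethers, the ring or the chain. The product is handled under inert gas.

## Compound list

1 | docosan-1-ol | CCCCCCCCCCCCCCCCCCCCCCO | starting material
2 | docosanal | CCCCCCCCCCCCCCCCCCCCCC=O | intermediate
3 | dimethyl (1-diazo-2-oxopropyl)phosphonate | CC(=O)C(=[N+]=[N-])P(=O)(OC)OC | starting material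
4 | benzyl alcohol | OCc1ccccc1 | starting material
5 | dimethyl [1-(benzyloxy)-2-oxopropyl]phosphonate (racemic) | CC(=O)C(OCc1ccccc1)P(=O)(OC)OC | intermediate
6 | (Z)-3-(benzyloxy)pentacos-3-en-2-one | CCCCCCCCCCCCCCCCCCCCC/C=C(\OCc1ccccc1)C(C)=O | intermediate
7 | dimethyl malonate | COC(=O)CC(=O)OC | starting material
8 | dimethyl 2-[3-(benzyloxy)-2-oxopentacosan-4-yl]propanedioate (Michael adduct, diastereomer mixture, not isolated) | CCCCCCCCCCCCCCCCCCCCCC(C(OCc1ccccc1)C(C)=O)C(C(=O)OC)C(=O)OC | intermediate
9 | methyl 5-(benzyloxy)-6-heneicosyl-2,4-dioxocyclohexane-1-carboxylate (diastereomer mixture) | COC(=O)C1C(=O)CC(=O)C(OCc2ccccc2)C1CCCCCCCCCCCCCCCCCCCCC | intermediate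
10 | 5-(benzyloxy)-6-heneicosyl-2,4-dioxocyclohexane-1-carboxylic acid (not isolated) | OC(=O)C1C(=O)CC(=O)C(OCc2ccccc2)C1CCCCCCCCCCCCCCCCCCCCC | intermediate
11 | 4-(benzyloxy)-5-heneicosylcyclohexane-1,3-dione (diastereomer mixture) | O=C1CC(=O)C(OCc2ccccc2)C(CCCCCCCCCCCCCCCCCCCCC)C1 | intermediate
12 | 6-(benzyloxy)-5-heneicosyl-3-methoxycyclohex-2-en-1-one (not isolated) | COC1=CC(=O)C(OCc2ccccc2)C(CCCCCCCCCCCCCCCCCCCCC)C1 | intermediate
13 | 2-(benzyloxy)-1-heneicosyl-3,5-dimethoxybenzene | CCCCCCCCCCCCCCCCCCCCCc1cc(OC)cc(OC)c1OCc2ccccc2 | intermediate
14 | 6-n-heneicosyl-2,4-dimethoxyphenol | CCCCCCCCCCCCCCCCCCCCCc1cc(OC)cc(OC)c1O | target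

## Step count and least certain steps

Total step count: 7.
Longest linear sequence: 6 steps, either 1 → 2 → 6 → 9 → 11 → 13 → 14 (steps 1, 3, 4, 5, 6, 7) or, equally long, from 3 through steps 2 to 7.

**Step 4 (key step, Proposed new method).**
- *Risk.* The conjugate addition may stall. The double bond is deactivated by the alpha oxygen donor and hindered by the chain, so the addition equilibrium may lie on the side of the starting materials. Prolonged heating with methoxide would then favour self-condensation of the methyl ketone and migration of the double bond out of conjugation.
- *Fallback.* It sets out from 2 and comes back to the route at 12. It builds the ring without the oxygen and adds the oxygen afterwards, using known reactions only. Wittig olefination of 2 with 1-(triphenylphosphoranylidene)propan-2-one gives (E)-pentacos-3-en-2-one F1. The established annulation of this plain enone with 7 and NaOMe gives methyl 6-heneicosyl-2,4-dioxocyclohexane-1-carboxylate F2, and saponification with decarboxylation gives 5-heneicosylcyclohexane-1,3-dione F3. Because F3 is symmetrical, etherification in methanol with catalytic p-toluenesulfonic acid gives a single enol ether, 5-heneicosyl-3-methoxycyclohex-2-en-1-one F4. Kinetic deprotonation with LDA in THF takes place at C6, next to the chain-bearing carbon. Oxidation of this enolate with 2-(phenylsulfonyl)-3-phenyloxaziridine gives 6-hydroxy-5-heneicosyl-3-methoxycyclohex-2-en-1-one F5. Benzyl 2,2,2-trichloroacetimidate with catalytic CF3SO3H then converts F5 into 12, which enters step 6 or its fallback as an isolated compound.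

**Step 6 (Proposed new method).**
- *Risk.* Acid-induced loss of the benzyloxy group with non-oxidative aromatisation is the main danger, since 11 already stands at the oxidation level of an arene plus an alcohol. Secondary risks are iodination of the very electron-rich product ring and premature cleavage of the benzyl ether by the HI that accumulates.
- *Fallback.* It sets out from 11 and comes back at 13. It separates etherification, oxidation and methylation and keeps the oxidation free of acid. Catalytic p-toluenesulfonic acid in methanol at room temperature stops at the enol ether of the less hindered carbonyl, 12, which is isolated. LDA removes the proton on the benzyloxy-bearing carbon, and Me3SiCl traps the enolate as 1-(benzyloxy)-6-heneicosyl-4-methoxy-2-(trimethylsilyloxy)cyclohexa-1,3-diene F6, in which the benzyloxy group sits on a double bond and cannot leave. Dehydrogenation of this silyl dienol ether with DDQ buffered by 2,6-lutidine gives, after aqueous work-up, 2-(benzyloxy)-3-heneicosyl-5-methoxyphenol F7. MeI with K2CO3 in acetone converts F7 into 13.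

**Step 5.**
- *Risk.* Eliminative aromatisation may occur during the warm acid stage. The enolised, hindered ester may also hydrolyse incompletely, which would tempt toward forcing base and retro-Claisen ring opening.
- *Fallback.* It sets out from 6 and comes back at 11. It replaces hydrolysis with a neutral unmasking of the carboxyl group. Enone 6 is annulated as in step 4, but with diallyl malonate F8 and NaH in THF, to give allyl 5-(benzyloxy)-6-heneicosyl-2,4-dioxocyclohexane-1-carboxylate F9. Pd(PPh3)4 and morpholine in THF at room temperature (Tsuji–Trost deallylation) release 10, which should decarboxylate at or slightly above room temperature to 11 without any hot aqueous acid or base.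

**Step 3.**
- *Risk.* Olefination may be sluggish, because the alkoxy-substituted phosphonate anion is hindered and less nucleophilic. This would give the base time to trigger self-aldol of the enolisable aldehyde. Poor geometric selectivity is possible but harmless.
- *Fallback.* It sets out from 2 and comes back at 6. It forms the same bond by aldol addition and elimination. 1-(Benzyloxy)propan-2-one F10 is enolised with Bu2BOTf and iPr2NEt, and addition to 2 through its oxygenated carbon gives 3-(benzyloxy)-4-hydroxypentacosan-2-one F11. MsCl with Et3N gives 3-(benzyloxy)-2-oxopentacosan-4-yl methanesulfonate F12, and DBU eliminates it to the conjugated Z enone 6. The price is the question of which side of F10 enolises, which the phosphonate route avoids.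

## Further compounds

F1 | step 4 | (E)-pentacos-3-en-2-one | CCCCCCCCCCCCCCCCCCCCC/C=C/C(C)=O
F2 | step 4 | methyl 6-heneicosyl-2,4-dioxocyclohexane-1-carboxylate (diastereomer mixture) | COC(=O)C1C(=O)CC(=O)CC1CCCCCCCCCCCCCCCCCCCCC
F3 | step 4 | 5-heneicosylcyclohexane-1,3-dione | O=C1CC(=O)CC(CCCCCCCCCCCCCCCCCCCCC)C1
F4 | step 4 | 5-heneicosyl-3-methoxycyclohex-2-en-1-one (racemic) | COC1=CC(=O)CC(CCCCCCCCCCCCCCCCCCCCC)C1
F5 | step 4 | 6-hydroxy-5-heneicosyl-3-methoxycyclohex-2-en-1-one (racemic, diastereomer mixture) | COC1=CC(=O)C(O)C(CCCCCCCCCCCCCCCCCCCCC)C1
F6 | step 6 | 1-(benzyloxy)-6-heneicosyl-4-methoxy-2-(trimethylsilyloxy)cyclohexa-1,3-diene (racemic) | COC1=CC(O[Si](C)(C)C)=C(OCc2ccccc2)C(CCCCCCCCCCCCCCCCCCCCC)C1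
F7 | step 6 | 2-(benzyloxy)-3-heneicosyl-5-methoxyphenol | CCCCCCCCCCCCCCCCCCCCCc1cc(OC)cc(O)c1OCc2ccccc2
F8 | step 5 | diallyl malonate | C=CCOC(=O)CC(=O)OCC=C
F9 | step 5 | allyl 5-(benzyloxy)-6-heneicosyl-2,4-dioxocyclohexane-1-carboxylate (diastereomer mixture) | C=CCOC(=O)C1C(=O)CC(=O)C(OCc2ccccc2)C1CCCCCCCCCCCCCCCCCCCCC
F10 | step 3 | 1-(benzyloxy)propan-2-one | CC(=O)COCc1ccccc1
F11 | step 3 | 3-(benzyloxy)-4-hydroxypentacosan-2-one (racemic, diastereomer mixture) | CCCCCCCCCCCCCCCCCCCCCC(O)C(OCc1ccccc1)C(C)=O
F12 | step 3 | 3-(benzyloxy)-2-oxopentacosan-4-yl methanesulfonate (racemic, diastereomer mixture) | CCCCCCCCCCCCCCCCCCCCCC(OS(C)(=O)=O)C(OCc1ccccc1)C(C)=O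
A1 | alternative 1 | (2-heneicosyl-4,6-dimethoxyphenyl)boronic acid | CCCCCCCCCCCCCCCCCCCCCc1cc(OC)cc(OC)c1B(O)O
A2 | alternative 1 | 2-iodo-3,5-dimethoxyphenyl trifluoromethanesulfonate | COc1cc(OC)c(I)c(OS(=O)(=O)C(F)(F)F)c1
A3 | alternative 1 | heneicosylmagnesium bromide | CCCCCCCCCCCCCCCCCCCCC[Mg]Br
A4 | alternative 2 | 4-(tert-butyldimethylsilyloxy)-3-heneicosyl-5-methoxyphenol | CCCCCCCCCCCCCCCCCCCCCc1cc(O)cc(OC)c1O[Si](C)(C)C(C)(C)C
A5 | alternative 2 | 4-(tert-butyldimethylsilyloxy)-3-methoxy-4-(tricos-1-en-2-yl)cyclobut-2-en-1-one (racemic) | C=C(CCCCCCCCCCCCCCCCCCCCC)C1(O[Si](C)(C)C(C)(C)C)C(OC)=CC1=O
A6 | alternative 3 | methyl 2-heneicosyl-4,6-dihydroxybenzoate | CCCCCCCCCCCCCCCCCCCCCc1cc(O)cc(O)c1C(=O)OC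
A7 | alternative 3 | methyl 3,5,7-trioxooctacosanoate | CCCCCCCCCCCCCCCCCCCCCC(=O)CC(=O)CC(=O)CC(=O)OC
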